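The closed, stirred vessel held X with a trace of D, and the red run had followed E in this very flask.

- red: X 10 mM; D 0.2 mol%; the very flask that is asked about, followed so far
- flask: X 10 mM; D 0.2 mol%; time 6.0 d

red run (percent of the X charged)

| time / h | E / % |
|---|---|
| 15.0 | 8.8 |
| 30.0 | 14.2 |
| 40.0 | 16.3 |
| 60.0 | 19.8 |
| 72.0 | 21.8 |
| 96.0 | 23.5 |

(each reading ± 0.5 percentage points)

- oak: at 6.0 d add X, 50.0% of the amount charged, then wait 3.0 d
- larch: change nothing and wait 3.0 d more
- elm: at 6.0 d take out 90% of the E then present, then wait 3.0 d
- alder: at 6.0 d add D, 50.0% of the amount charged, then wait 3.0 d

- what is taken out of E is counted as made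
- additions bring no volume worth counting

- E, in percent of the X first charged, at 6.0 d
- what to do for the largest gain in E; "none" if nothing gains more than 2 percentage points (oak / larch / elm / alder / none)
- E present, with what was taken out counted in, in percent of the X first charged, after elm
- E present, with what was taken out counted in, in percent of the X first charged, after alder

I looked for the concentration that set the order of the rate. I took the rate as proportional to c_D and to the distance of E from a plateau, which makes the approach pseudo-first-order, with a relaxation time τ at fixed c_D. Fitting the speeds of the first and last reading pairs against E gave both numbers, so I asked which reading mattered. Raising the first reading by 0.5 percentage points gave τ 42.6 h and plateau 25.7%. Raising the last gave 42.5 h and 26.8%, a higher plateau. Even then, hardly any of the distance remained at 6.0 d, so the plateau carried the answer and the last readings carried the plateau.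

As read, τ, the time in which the distance to the plateau falls by a factor e, was 38.6 h, and the plateau 25.4%, so E at 6.0 d came to 24.8%. My fit did not separate equilibrium from dying D. I wagered on equilibrium, with the plateau as a fixed share of the X and E present. That gave 39.4% after elm, 36.0% after oak and 25.3% after alder, so I chose elm.

The forecast differed, with 24.6%, alder, 25.2% after elm and 33.5% after alder: “I judge catalyst death somewhat more likely”.

The flask gave 25.3% at 6.0 d, and elm was best, reaching 38.5%, a gain of 13 points; alder reached 26.1%.

    X + D ⇌ G (K = 17.0 M⁻¹, k = 670 M⁻¹ h⁻¹)
    G ⇌ D + E (K = 0.0210 M, k = 50.0 h⁻¹)
    D + E → J (k = 1.20 M⁻¹ h⁻¹)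

In this flask at 144 h, the step D + E → J took E with a half-life of 1800 d, far longer than the 6.0 d the flask had stood. At that time 74.3% of the catalyst could still turn over, while E stood at 25.3% and X at 74.6%. For a neighbour flask with 0.08 mol% of D, I held the plateau as read and scaled τ inversely with the loading of D, to 96.4 h, which gives 19.7% at 6.0 d; that flask gave 19.8%.

The earlier runs and the new flask stem from a simulated flask on assumed constants, noise included.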